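All runs were computed with constants of no real substance; scatter was added.

The vessel is closed, stirred and isothermal, and a short meeting took up what stands in the flask at 80 min and which option gains target. The grey run is this same flask, followed so far.

common to all: free catalyst 2.5 mol%
- grey: starting material 20 mM; reagent 0.95 equiv; second substrate 1 equiv; the very flask that is asked about, followed so far
- amber: starting material 30 mM; reagent 0.95 equiv; second substrate 1 equiv; run made earlier
- flask: starting material 20 mM; reagent 0.950 equiv; second substrate 1.00 equiv; time 80 min

grey run (percent of the starting material charged)

| time / min | target / % | starting material / % |
|---|---|---|
| 3.00 | 47 | 54 |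
| 10.0 | 47 | 51 |
| 15.0 | 48 | 54 |
| 25.0 | 46 | 52 |
| 40.0 | 47 | 52 |
| 50.0 | 48 | 52 |

amber run (percent of the starting material charged)

| time / s | target / % | starting material / % |
|---|---|---|
| 10.0 | 24 | 75 |
| 12.0 | 26 | 74 |
| 20.0 | 35 | 66 |
| 40.0 | 46 | 55 |
| 60.0 | 47 | 51 |
| 90.0 | 53 | 41 |

(readings scatter by 1.5 percentage points)

1. target, in percent of the starting material first charged, at 80 min
2. what to do for the largest gain in target; "none" if nothing gains more than 2 percentage points (Thursday's / Sunday's / Wednesday's / Monday's / none)
3. target present, with what was taken out counted in, in percent of the starting material first charged, after Thursday's
4. target present, with what was taken out counted in, in percent of the starting material first charged, after Monday's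

- Thursday's: at 80 min add free catalyst, 50.0% of the amount charged, then wait 40 min
- Sunday's: at 80 min take out 90% of the target then present, then wait 40 min
- Wednesday's: change nothing and wait 40 min more
- Monday's: at 80 min add reagent, 50.0% of the amount charged, then wait 40 min

- target that was removed still counts
- the analysis behind the earlier runs scatters by 1.5 percentage points, standard deviation
- additions bring no volume worth counting

The first speaker reported that target in the flask lies flat from 3.00 min to 50.0 min, averaging 47.2%, well below what the reagent, the limiting reagent at 0.95 equiv, allows. The second speaker objected that a flat line says that net reaction has stopped but not why, and that a balance and a dead catalyst both draw such a line.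

The third speaker went to the board and took the dead catalyst. She argued that if turnover and catalyst loss both go as [starting material][free catalyst], and turnover also as [reagent], then target made per catalyst lost is proportional to [reagent], so log10 [reagent] falls in a straight line against catalyst lost. In the flask [reagent] goes from 19.0 mM to 9.57 mM on 0.500 mM of catalyst, so the slope is 0.596 /mM. She called this the reach, the powers of ten of [reagent] taken down per millimolar of catalyst charged.

For the amber run, with 0.750 mM of catalyst, she reckoned a stop at 61.1%, above the last reading of 53%, which was still climbing from 47%. The meeting agreed that the amber readings do not contradict this and do not prove it, and committed to it.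

On that reckoning the flask holds 47.2% at 80 min, and Monday's, Sunday's and Wednesday's leave it there, with the 0.500 mM of catalyst counted as lost. Thursday's catalyst is reckoned to take [reagent] down by 0.149 powers of ten, giving 61.1%, so Thursday's was the meeting's choice.

The forecast gave 47.3% (from 46.3% to 48.3%), Sunday's as best, 47.3% after Thursday's and 56% after Monday's, saying “I read this as equilibrium”, so it parts from the meeting on all but the first.

The flask gives 46.1% at 80 min, Thursday's as best with a gain of 12 percentage points, 57.7% after Thursday's against the meeting's 61.1%, and 46.1% after Monday's.

    starting material + reagent + free catalyst ⇌ free catalyst + target (K = 1400 /M, k = 1700 /M²/s)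
    second substrate + reagent + free catalyst → free catalyst + second product (k = 120 /M²/s)
    starting material + free catalyst → spent catalyst (k = 1.20 /M/s)

In the flask the forward rate of the step to target alone gives starting material a half-life of 1.6 min at 0.414 min, against 19 min by the step to spent catalyst with the charges held, and at 8.00 min free catalyst stands at 0.154% of its charge with target at 46.0%. The reach applied to the neighbour charged with 6.2 mol% of free catalyst, its other charges as in the flask, leaves 18.2% of its reagent, and at 80.0 min that neighbour holds 68.3% target and 17.8% of its reagent.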